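## Structural features

The target is a trans-fused 3a,6,7,7a-tetrahydro-3H-indene: a cyclopentene (C1=C2; ethyl on C1, methyl on C3) fused through C3a–C7a to a cyclohexene (C4=C5; methyl on C4). Five stereocentres are contiguous (C3–C3a–C7a–C7–C6): H-3a and H-7a are anti, the C3 methyl is anti to C4, and C7 (CH3, CO2H) and C6 (C2H5, dienyl) are adjacent all-carbon quaternary centres, with CO2H syn to H-7a and syn to the dienyl arm. C6 carries the (1E,3E)-2-methyl-4-phenylbuta-1,3-dienyl chain, a styryl diene sensitive to acid, oxygen and light; the CO2H on C7 is neopentyl-like and would be hard to free from an ester. The trans ring fusion flanked by two ring double bonds is strained and has no epimerisable position, so it cannot be corrected late. The real difficulty is the C6–C7 bond: two vicinal quaternary centres whose relative configuration must also be locked to C7a and C3a. The feature the plan exploits is that the carboxyl carbon on C7 (called C8) and C4 are 1,4-related across the six-membered ring while C4=C5 is allylic to C6, so C7–C8(=O)···C4=C5–C6 is the product pattern of a [3,3] shift. Reconnecting C8 to C4 through oxygen turns the cyclohexene into a six-membered lactone (O, C8, C7, C7a, C3a, C4) with a C5=C6 alkenyl group on C4, in which the ketene acetal geometry is fixed by the ring and the trans-fused cyclopentene allows a single boat.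

## Logic of the disconnections

**28 ⇒ 25 + 26.** Cut: the C2′–C3′ σ-bond of the dienyl arm (sp2–sp2). Reason: the fragile styryl diene is made last, and until then C6 carries only a 1-propynyl group, which is small, linear and stable to base and heat. Gain: eight carbons and both side-chain double bonds are removed; 25 has no sensitive group. Demand: syn, regioselective hydrometalation of a neopentyl methylalkyne beside a free CO2H, then a stereoretentive sp2–sp2 coupling.

**25 ⇒ 21 (key).** Cut: C6–C7, with O–C4 re-formed and the double bond moved from C4=C5 to C5=C6. Reason: the cut falls on the hardest bond and replaces the carbocycle by a lactone whose enolate geometry is fixed by the ring. Gain: both quaternary centres and the cyclohexene vanish; what is left is one lactone α-C–H, one carbinol stereocentre (C4) and one E-alkene. Demand: C4 must carry the alkenyl arm syn to H-3a, ethyl must be cis to C4 on C5=C6, the enolate must be silylated on oxygen, and the sigmatropic path must beat heterolysis of the tertiary allylic C–O bond. An open-chain ester would not serve, because there neither the ketene acetal geometry nor the reacting face is fixed.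

**21 ⇒ 19 ⇒ 17 + 18 ⇒ 15.** Cuts: C7–CH3; the C6–C(sp) bond of the enyne; C6–I and C5–H back to an alkyne. Reason: the trisubstituted alkene is built from an alkyne by syn hydrometalation, which delivers exactly the needed geometry. The C7 methyl goes in last so that earlier lactones are single compounds. Gain: 15 is a simple alkynyl lactone. Demand: zirconium must go to the carbon remote from C4; iodination and coupling must retain geometry; the C7 configuration is irrelevant because it is erased in the key step.

**15 ⇒ 12 ⇒ 9 + 10.** Cuts: the C4–C5 bond and the O–C8 acyl bond. Reason: acetylide addition to a methyl ketone and lactonisation occur in one flask. Gain: the lactone ring and C5/C6 come from a keto ester and a C4 alkyne. Demand: the acyclic addition gives both C4 epimers, so a thermodynamic correction at C4 is needed that does not touch C3a.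

**9 ⇒ 8 ⇒ 7 ⇒ 5 ⇒ 4 ⇒ 1 + 2.** Cuts: C4=O back to a vinyl group; C1–CH2CH3; C3–CH3 together with C1–OTf; then C7a–C7 and C3a–C4. Reason: a 4-silyloxycyclopentenone three-component coupling sets C3a and C7a trans; the silyloxy group is then expelled to give the enone that accepts the C3 methyl anti to C3a and leaves a regiodefined enolate for the C1=C2 triflate. Gain: all three cyclopentene stereocentres descend from the single stereocentre of 1. Demand: enolate alkylation before equilibration, and elimination without double-bond migration.

## Other disconnections considered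

**Alternative 1:** (the first that comes to mind) cut C3a–C7a and C6–C7 together. Forward key step: intramolecular Diels–Alder reaction of the linear hexaenoic acid A1 (diene C7=C8–C9=C10, dienophile C2=C3). Grounds for not choosing it:
- Exo/endo and facial selectivity rest on the single doubly allylic stereocentre of A1, which is itself prone to 1,5-hydrogen shift.
- The required trans-fused adduct needs the ethyl group on the inside (Z) position of the diene terminus, which retards the cycloaddition.
- A1 contains three overlapping diene units and a (4Z)-trisubstituted alkene, so there is regiochemical ambiguity and a long, geometry-sensitive polyene assembly.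
- In the chosen plan both quaternary centres are fixed by a tethered, stereospecific event on a robust substrate.

**Alternative 2:** cut C6–C7 in an open chain, then C4=C5. Forward key step: Ireland–Claisen rearrangement of the open-chain allyl ester A2 to the diene acid A3, followed by ring-closing metathesis of the isopropenyl and vinyl groups. Grounds: the ketene acetal of an α,α-disubstituted ester forms as an E/Z mixture, and the face is biased only by C7a through a free rotor, so C7 and C6 are not reliably set. The metathesis must then close a trisubstituted alkene between two neopentyl positions in the presence of the polyene. The lactone version removes both uncertainties and makes ring closure and C–C bond formation one event.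

**Alternative 3:** cut C6–C1′ and C7–CH3. Forward key step: conjugate addition of an alkenyl cuprate to C6 of the bicyclic dienoate A4, then enolate C-methylation at C7. Grounds: the β-carbon is fully substituted and part of a cross-conjugated dienoate, so 1,6-addition at C4 or no addition is expected. C6 and C7 would be set by two independent facial choices with no stereospecific link, and A4 already requires the strained trans-fused diene.

Key step: step 11

Assumption: the SMILES is read as the trans-fused (3R,3aS,6S,7R,7aR) isomer; C1–C7a are the indene locants of 28, C8 is the carboxyl carbon and C1′–C4′ are the dienyl carbons, and these labels are used for all intermediates.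

## Route

**Step 1**
Reactants: 1 (R)-4-[(tert-butyldimethylsilyl)oxy]cyclopent-2-en-1-one; 2 methyl bromoacetate
Product: 4 methyl 2-[(1R,2R,3R)-3-[(tert-butyldimethylsilyl)oxy]-5-oxo-2-vinylcyclopentyl]acetate, via bromomagnesium enolate 3 (not isolated)
Conditions: CH2=CHMgBr (2 equiv), CuBr·SMe2 (1 equiv), THF, −78 °C; then 2, HMPA, −78 → −30 °C
Reagents that add atoms: vinylmagnesium bromide, C=C[Mg]Br
Why: The vinyl cuprate adds 1,4 anti to the silyloxy group (sets C3a), and the regiodefined enolate 3 is C-alkylated by the reactive α-bromo ester anti to the new vinyl group (sets C7a); this is a prostaglandin-type three-component coupling (conjugate addition/enolate alkylation).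

**Step 2**
Reactants: 4 methyl 2-[(1R,2R,3R)-3-[(tert-butyldimethylsilyl)oxy]-5-oxo-2-vinylcyclopentyl]acetate
Product: 5 methyl 2-[(1R,5S)-2-oxo-5-vinylcyclopent-3-en-1-yl]acetate
Conditions: DBU, CH2Cl2, 0 °C, short contact
Reagents that add atoms: none
Why: E1cB loss of silanolate from the β-silyloxy ketone gives the 4,5-trans enone; the silyloxy stereocentre has relayed its chirality to C3a and is erased, and cold, brief base treatment avoids γ-deprotonation at C3a.

**Step 3**
Reactants: 5 methyl 2-[(1R,5S)-2-oxo-5-vinylcyclopent-3-en-1-yl]acetate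
Product: 7 all-trans methyl 2-[4-methyl-2-(trifluoromethylsulfonyloxy)-5-vinylcyclopent-2-en-1-yl]acetate, via lithium enolate 6 (not isolated)
Conditions: Me2CuLi (from MeLi, CuI), Et2O, −78 °C; then PhNTf2, THF, −78 → 0 °C
Reagents that add atoms: lithium dimethylcuprate, [Li+].C[Cu-]C; N-phenylbis(trifluoromethanesulfonimide), O=S(=O)(N(c1ccccc1)S(=O)(=O)C(F)(F)F)C(F)(F)F
Why: Cuprate 1,4-addition puts CH3 on C3 anti to the adjacent C3a vinyl group (sets C3), and the enolate 6, formed only between C1 and C2, is triflated on oxygen, which fixes the position of the future C1=C2 bond (conjugate addition/enolate triflation).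

**Step 4**
Reactants: 7 all-trans methyl 2-[4-methyl-2-(trifluoromethylsulfonyloxy)-5-vinylcyclopent-2-en-1-yl]acetate
Product: 8 all-trans methyl 2-(2-ethyl-4-methyl-5-vinylcyclopent-2-en-1-yl)acetate
Conditions: EtMgBr, Fe(acac)3 (5 mol%), THF/NMP, −30 °C
Reagents that add atoms: ethylmagnesium bromide, CC[Mg]Br
Why: Iron-catalysed Kumada-type coupling of an enol triflate with an alkyl Grignard reagent is fast at low temperature, tolerates the methyl ester and the vinyl group and avoids β-hydride loss from ethyl; no stereocentre is touched.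

**Step 5**
Reactants: 8 all-trans methyl 2-(2-ethyl-4-methyl-5-vinylcyclopent-2-en-1-yl)acetate
Product: 9 all-trans methyl 2-(5-acetyl-2-ethyl-4-methylcyclopent-2-en-1-yl)acetate
Conditions: PdCl2 (10 mol%), CuCl, O2 (1 atm), DMF/H2O 7:1, rt
Reagents that add atoms: water, O
Why: Wacker oxidation is selective for the monosubstituted alkene and gives the methyl ketone (Markovnikov), while the trisubstituted ring alkene is inert; C3a, now α to a ketone, already sits in its thermodynamically preferred all-trans arrangement.

**Step 6**
Reactants: 9 all-trans methyl 2-(5-acetyl-2-ethyl-4-methylcyclopent-2-en-1-yl)acetate; 10 but-1-yne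
Product: 12 trans-fused 1-(but-1-yn-1-yl)-5-ethyl-1,7-dimethyl-4,4a,7,7a-tetrahydrocyclopenta[c]pyran-3(1H)-one (both C4 epimers), via lithium alkoxide 11 (not isolated)
Conditions: 10, n-BuLi, THF, −78 °C; then 9, −78 → 23 °C
Reagents that add atoms: none
Why: 1,2-Addition of the lithium acetylide to the methyl ketone gives alkoxide 11, which acylates itself on the neighbouring methyl ester on warming (δ-lactone); the acyclic addition has no reliable facial bias, so C4 forms as both epimers and is corrected in step 7.

**Step 7**
Reactants: 12 trans-fused 1-(but-1-yn-1-yl)-5-ethyl-1,7-dimethyl-4,4a,7,7a-tetrahydrocyclopenta[c]pyran-3(1H)-one (both C4 epimers)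
Product: 15 the single C4 epimer of 12 with the butynyl group syn to H-3a, via dicobalt hexacarbonyl complexes 13 (not isolated), via equatorial dicobalt hexacarbonyl complex 14 (not isolated)
Conditions: Co2(CO)8, CH2Cl2, rt; HBF4·OEt2 (20 mol%), −20 → 0 °C; then CAN, acetone, −10 °C
Reagents that add atoms: none
Why: Nicholas chemistry: the Co2(CO)6-complexed alkyne stabilises the tertiary propargylic cation, so catalytic acid reversibly ionises the lactone C4–O bond and the tethered carboxyl recloses it. Under this thermodynamic control the bulky cluster takes the pseudo-equatorial site (syn to H-3a) with CH3 pseudo-axial, funnelling both epimers into 14. Oxidative decomplexation returns the alkyne without touching C4.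

**Step 8**
Reactants: 15 the single C4 epimer of 12 with the butynyl group syn to H-3a
Product: 17 trans-fused 5-ethyl-1-[(E)-2-iodobut-1-en-1-yl]-1,7-dimethyl-4,4a,7,7a-tetrahydrocyclopenta[c]pyran-3(1H)-one, via alkenylzirconocene 16 (not isolated)
Conditions: Cp2Zr(H)Cl, THF, rt; then I2, 0 °C
Reagents that add atoms: iodine, II
Why: Hydrozirconation is syn and places zirconium on the alkyne carbon remote from the quaternary C4, and iodinolysis retains configuration, so ethyl ends cis to C4 and iodine trans (the E iodide); distal zirconium has no β-leaving group, so the lactone survives.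

**Step 9**
Reactants: 17 trans-fused 5-ethyl-1-[(E)-2-iodobut-1-en-1-yl]-1,7-dimethyl-4,4a,7,7a-tetrahydrocyclopenta[c]pyran-3(1H)-one; 18 propyne
Product: 19 trans-fused 5-ethyl-1-[(E)-2-ethylpent-1-en-3-yn-1-yl]-1,7-dimethyl-4,4a,7,7a-tetrahydrocyclopenta[c]pyran-3(1H)-one
Conditions: 18, PdCl2(PPh3)2 (3 mol%), CuI (6 mol%), Et3N, THF, rt
Reagents that add atoms: none
Why: Sonogashira coupling of the alkenyl iodide proceeds with retention of alkene geometry, giving the E enyne with ethyl cis to C4; the fully substituted alkene terminus shields the tertiary allylic lactone from ionisation by Pd(0) at room temperature.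

**Step 10**
Reactants: 19 trans-fused 5-ethyl-1-[(E)-2-ethylpent-1-en-3-yn-1-yl]-1,7-dimethyl-4,4a,7,7a-tetrahydrocyclopenta[c]pyran-3(1H)-one
Product: 21 trans-fused 5-ethyl-1-[(E)-2-ethylpent-1-en-3-yn-1-yl]-1,4,7-trimethyl-4,4a,7,7a-tetrahydrocyclopenta[c]pyran-3(1H)-one (C7 epimers), via lithium enolate 20 (not isolated)
Conditions: LDA, THF, −78 °C; then MeI, −78 → −40 °C
Reagents that add atoms: iodomethane, CI
Why: Kinetic enolate formation at the only acidic position (C7) and C-methylation (lactone α-alkylation); the new centre forms as an epimer mixture, which does not matter because C7 becomes sp2 again in step 11.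

**Step 11**
Reactants: 21 trans-fused 5-ethyl-1-[(E)-2-ethylpent-1-en-3-yn-1-yl]-1,4,7-trimethyl-4,4a,7,7a-tetrahydrocyclopenta[c]pyran-3(1H)-one (C7 epimers)
Product: 25 (3R,3aS,6R,7R,7aR)-1,6-diethyl-3,4,7-trimethyl-6-(prop-1-yn-1-yl)-3a,6,7,7a-tetrahydro-3H-indene-7-carboxylic acid, via lithium enolate 22 (not isolated), via silyl ketene acetal 23 (not isolated), via silyl ester 24 (not isolated)
Conditions: LDA, THF/DMPU, −78 °C; TBSCl, −78 → 23 °C; then PhMe, 110 °C; then 1 M HCl, THF
Reagents that add atoms: none
Why: LDA removes H-7 and TBSCl silylates oxygen to give 23, in which C7=C8–O–C4–C5=C6 is a 1,5-diene; heating drives a concerted suprafacial [3,3] shift (Ireland–Claisen) that forms C6–C7 as O–C4 breaks, and hydrolysis of silyl ester 24 frees the acid. The closest known reaction type is the Claisen ring contraction of silyl ketene acetals of 6-alkenyl δ-lactones to cyclohex-3-enecarboxylic acids. The cyclohexene (C3a–C4–C5–C6–C7–C7a) closes by C–C bond formation inside a six-membered pericyclic array that the lactone forces into a boat (bicyclo[2.2.2]-like, C7 and C4 as bridgeheads), the ring oxygen being extruded into the carboxyl group. C7 is controlled by the ring: the ketene acetal geometry is fixed (C7a cis to the ring oxygen) and C6 can arrive only on the face over which the C4 alkenyl arm lies, so CO2H ends syn to H-7a and CH3 anti. C6 is controlled by chirality transfer from C4 through the E C5=C6 bond: the group cis to C4 (ethyl) ends syn to the C7 methyl and the trans group (propynyl) syn to CO2H. The trans-fused cyclopentene fixes the sign of the C7–C7a–C3a–C4 torsion, and the helical twist of the boat matches it only for the C4 epimer present in 21, so the ring fusion both permits and gates the shift. The step needs O- rather than C-silylation (silyl chloride in THF/DMPU at −78 °C) and [3,3] rather than heterolysis of the tertiary allylic C4–O bond (non-polar solvent, no Lewis acid, a small linear propynyl group at the bond-forming terminus). Both C7 epimers of 21 converge in 23.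

**Step 12**
Reactants: 25 (3R,3aS,6R,7R,7aR)-1,6-diethyl-3,4,7-trimethyl-6-(prop-1-yn-1-yl)-3a,6,7,7a-tetrahydro-3H-indene-7-carboxylic acid; 26 (E)-(2-bromovinyl)benzene
Product: 28 (3R,3aS,6S,7R,7aR)-1,6-diethyl-3,4,7-trimethyl-6-[(1E,3E)-2-methyl-4-phenylbuta-1,3-dien-1-yl]-3a,6,7,7a-tetrahydro-3H-indene-7-carboxylic acid, via alkenylzirconocene 27 (not isolated)
Conditions: Cp2Zr(H)Cl (3 equiv), THF, 40 °C; then 26, Pd(PPh3)4 (5 mol%), ZnCl2 (20 mol%), rt; 1 M HCl work-up at 0 °C
Reagents that add atoms: none
Why: Syn hydrozirconation puts zirconium on the methyl-bearing alkyne carbon away from the quaternary C6 (the acid is carried as its zirconium carboxylate), and the zinc-assisted Negishi coupling with the E bromide is stereoretentive on both partners, giving the (1E,3E)-diene directly. No stereocentre is involved (the C6 descriptor changes from R to S only because the priorities change), and the mild acid work-up frees CO2H.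

## Compound list

1 | (R)-4-[(tert-butyldimethylsilyl)oxy]cyclopent-2-en-1-one | O=C1C[C@@H](O[Si](C)(C)C(C)(C)C)C=C1 | starting material
2 | methyl bromoacetate | COC(=O)CBr | starting material
3 | bromomagnesium enolate of 4-silyloxy-3-vinylcyclopentanone (vinyl anti to OTBS; not isolated) | Br[Mg]OC1=C[C@@H](C=C)[C@H](O[Si](C)(C)C(C)(C)C)C1 | intermediate
4 | methyl 2-[(1R,2R,3R)-3-[(tert-butyldimethylsilyl)oxy]-5-oxo-2-vinylcyclopentyl]acetate | O=C1C[C@@H](O[Si](C)(C)C(C)(C)C)[C@H](C=C)[C@H]1CC(=O)OC | intermediate
5 | methyl 2-[(1R,5S)-2-oxo-5-vinylcyclopent-3-en-1-yl]acetate | O=C1C=C[C@H](C=C)[C@H]1CC(=O)OC | intermediate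
6 | lithium enolate after methyl addition (CH3 anti to vinyl; not isolated) | [Li]OC1=C[C@@H](C)[C@H](C=C)[C@H]1CC(=O)OC | intermediate
7 | all-trans methyl 2-[4-methyl-2-(trifluoromethylsulfonyloxy)-5-vinylcyclopent-2-en-1-yl]acetate | O=S(=O)(OC1=C[C@@H](C)[C@H](C=C)[C@H]1CC(=O)OC)C(F)(F)F | intermediate
8 | all-trans methyl 2-(2-ethyl-4-methyl-5-vinylcyclopent-2-en-1-yl)acetate | CCC1=C[C@@H](C)[C@H](C=C)[C@H]1CC(=O)OC | intermediate
9 | all-trans methyl 2-(5-acetyl-2-ethyl-4-methylcyclopent-2-en-1-yl)acetate | CCC1=C[C@@H](C)[C@H](C(C)=O)[C@H]1CC(=O)OC | intermediate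
10 | but-1-yne | CCC#C | starting material
11 | lithium alkoxide of the tertiary propargylic alcohol (both C4 epimers; not isolated) | CCC1=C[C@@H](C)[C@H](C(C)(O[Li])C#CCC)[C@H]1CC(=O)OC | intermediate
12 | trans-fused 1-(but-1-yn-1-yl)-5-ethyl-1,7-dimethyl-4,4a,7,7a-tetrahydrocyclopenta[c]pyran-3(1H)-one, both C4 epimers (lactone C1 = C4 of 28; H-3a/H-7a anti; C3 methyl syn to H-3a) | CCC1=C[C@@H](C)[C@H](C2(C)C#CCC)[C@H]1CC(=O)O2 | intermediate
13 | hexacarbonyldicobalt complexes of 12 (both C4 epimers; not isolated) | CCC1=C[C@@H](C)[C@H](C2(C)C34C5(CC)[Co]3(=C=O)(=C=O)(=C=O)[Co]45(=C=O)(=C=O)=C=O)[C@H]1CC(=O)O2 | intermediate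
14 | hexacarbonyldicobalt complex of 15 (cluster pseudo-equatorial; not isolated) | CCC1=C[C@@H](C)[C@H]([C@@]2(C)C34C5(CC)[Co]3(=C=O)(=C=O)(=C=O)[Co]45(=C=O)(=C=O)=C=O)[C@H]1CC(=O)O2 | intermediate
15 | single C4 epimer of 12, butynyl syn to H-3a | CCC1=C[C@@H](C)[C@H]([C@@]2(C)C#CCC)[C@H]1CC(=O)O2 | intermediate
16 | (E)-alkenyl(chloro)zirconocene from 15 (Zr on C6, trans to C4; not isolated) | CCC1=C[C@@H](C)[C@H]([C@@]2(C)/C=C(/[Zr](Cl)(C3C=CC=C3)C3C=CC=C3)CC)[C@H]1CC(=O)O2 | intermediate
17 | trans-fused 5-ethyl-1-[(E)-2-iodobut-1-en-1-yl]-1,7-dimethyl-4,4a,7,7a-tetrahydrocyclopenta[c]pyran-3(1H)-one (alkenyl syn to H-3a) | CCC1=C[C@@H](C)[C@H]([C@@]2(C)/C=C(/I)CC)[C@H]1CC(=O)O2 | intermediate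
18 | propyne | CC#C | starting material
19 | trans-fused 5-ethyl-1-[(E)-2-ethylpent-1-en-3-yn-1-yl]-1,7-dimethyl-4,4a,7,7a-tetrahydrocyclopenta[c]pyran-3(1H)-one | CCC1=C[C@@H](C)[C@H]([C@@]2(C)/C=C(/C#CC)CC)[C@H]1CC(=O)O2 | intermediate
20 | lithium enolate of 19 (not isolated) | CCC1=C[C@@H](C)[C@H]([C@@]2(C)/C=C(/C#CC)CC)[C@H]1C=C(O[Li])O2 | intermediate
21 | trans-fused 5-ethyl-1-[(E)-2-ethylpent-1-en-3-yn-1-yl]-1,4,7-trimethyl-4,4a,7,7a-tetrahydrocyclopenta[c]pyran-3(1H)-one (C7 epimers) | CCC1=C[C@@H](C)[C@H]([C@@]2(C)/C=C(/C#CC)CC)[C@H]1C(C)C(=O)O2 | intermediate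
22 | lithium enolate of 21 (not isolated) | CCC1=C[C@@H](C)[C@H]([C@@]2(C)/C=C(/C#CC)CC)[C@H]1C(C)=C(O[Li])O2 | intermediate
23 | tert-butyldimethylsilyl ketene acetal of 21 (not isolated) | CCC1=C[C@@H](C)[C@H]([C@@]2(C)/C=C(/C#CC)CC)[C@H]1C(C)=C(O[Si](C)(C)C(C)(C)C)O2 | intermediate
24 | tert-butyldimethylsilyl ester of 25 (not isolated) | CCC1=C[C@@H](C)[C@@H]2C(C)=C[C@@](C#CC)(CC)[C@](C)(C(=O)O[Si](C)(C)C(C)(C)C)[C@@H]12 | intermediate
25 | (3R,3aS,6R,7R,7aR)-1,6-diethyl-3,4,7-trimethyl-6-(prop-1-yn-1-yl)-3a,6,7,7a-tetrahydro-3H-indene-7-carboxylic acid | CCC1=C[C@@H](C)[C@@H]2C(C)=C[C@@](C#CC)(CC)[C@](C)(C(=O)O)[C@@H]12 | intermediate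
26 | (E)-(2-bromovinyl)benzene | Br/C=C/c1ccccc1 | starting material
27 | alkenyl(chloro)zirconocene from 25, carboxyl as zirconocene carboxylate (Zr trans to C6; not isolated) | CCC1=C[C@@H](C)[C@@H]2C(C)=C[C@@](/C=C(C)/[Zr](Cl)(C3C=CC=C3)C3C=CC=C3)(CC)[C@](C)(C(=O)O[Zr](Cl)(C3C=CC=C3)C3C=CC=C3)[C@@H]12 | intermediate
28 | (3R,3aS,6S,7R,7aR)-1,6-diethyl-3,4,7-trimethyl-6-[(1E,3E)-2-methyl-4-phenylbuta-1,3-dien-1-yl]-3a,6,7,7a-tetrahydro-3H-indene-7-carboxylic acid | CCC1=C[C@@H](C)[C@@H]2C(C)=C[C@@](/C=C(C)/C=C/c3ccccc3)(CC)[C@](C)(C(=O)O)[C@@H]12 | target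

## Step count and least certain steps

Total: 12 steps. Longest linear sequence: 12 steps (1 → 28); all other reactants (2, 10, 18, 26) are commercial.

**Step 11 (key step).** Most likely failure: the twisted boat carrying the trans-fused cyclopentene is reached too slowly, so heterolysis of the tertiary allylic C4–O bond of the ketene acetal (elimination to an open trienyne silyl ester) or C-silylation takes over. Fallback, with ring closure and C–C bond formation separated: it sets out from 9 and returns at 25.
- Wittig methylenation of 9 (Ph3P=CH2) gives the isopropenyl ester F1.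
- α-Methylation (LDA, MeI) and saponification give the acid F2.
- Esterification (DCC, DMAP) with (Z)-3-ethylhex-2-en-4-yn-1-ol F3 gives the allyl ester F4. F3 is made from pent-2-yn-1-ol by trans-hydroalumination/iodination and Sonogashira coupling with 18.
- An open-chain Ireland–Claisen rearrangement (KHMDS, TMSCl, toluene) forms C6–C7 in the diene acid F5. Stereocontrol then rests on ketene acetal geometry and is weaker, so the needed diastereomer must be separated.
- Ring-closing metathesis (second-generation Ru catalyst) of the isopropenyl and vinyl groups closes C4=C5 and gives 25. The hindered alkyne is tolerated or masked for this step.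

**Step 7.** Most likely failure: proton loss from the cobalt-stabilised tertiary cation (enyne formation, which could also scramble C3a) competing with reclosure, or consumption of the complex during oxidative decomplexation. Fallback, kinetic filtering instead of thermodynamic funnelling: it sets out from 12 and returns at 25. Steps 8–10 are run on the epimer mixture and give, beside 17, 19 and 21, the C4-epimeric iodide F6, the C4-epimeric enyne F7 and the C4-epimeric methyl lactone F8. In step 11 only 21 can reach the boat, because the epimer would need the opposite twist, which the trans ring fusion forbids. Acid 25 is then separated from unchanged F8 by extraction into aqueous base.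

**Step 1.** Most likely failure: proton transfer within enolate 3 before C-alkylation, leading to enolate equilibration, β-elimination of silanolate and polyalkylation. Fallback, with the two bond formations decoupled: it sets out from 1 and returns at 4. Copper-catalysed addition of vinylmagnesium bromide in the presence of TMSCl gives the silyl enol ether F9, which is isolated. MeLi then regenerates the regiodefined lithium enolate free of copper and magnesium salts, and alkylation with 2 in THF/HMPA at −78 °C gives 4.

**Step 12.** Most likely failure: incomplete or non-regioselective hydrozirconation of the neopentyl alkyne in the presence of the zirconium carboxylate, or slow transmetalation of the hindered alkenylzirconium so that protodemetalation wins. Fallback in two stages: it sets out from 25 and returns at 28. Hydrozirconation followed by iodine gives the vinyl iodide F10, which is isolable so that regioisomers can be removed. Suzuki coupling with commercial (E)-2-phenylvinylboronic acid (Pd(PPh3)4, K3PO4, THF/H2O) then gives 28.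

## Further compounds

F1 | step 11 | all-trans methyl 2-[2-ethyl-4-methyl-5-(prop-1-en-2-yl)cyclopent-2-en-1-yl]acetate | CCC1=C[C@@H](C)[C@H](C(C)=C)[C@H]1CC(=O)OC
F2 | step 11 | all-trans 2-[2-ethyl-4-methyl-5-(prop-1-en-2-yl)cyclopent-2-en-1-yl]propanoic acid (C7 epimers) | CCC1=C[C@@H](C)[C@H](C(C)=C)[C@H]1C(C)C(=O)O
F3 | step 11 | (Z)-3-ethylhex-2-en-4-yn-1-ol | OC/C=C(/CC)C#CC
F4 | step 11 | (Z)-3-ethylhex-2-en-4-yn-1-yl ester of F2 | CCC1=C[C@@H](C)[C@H](C(C)=C)[C@H]1C(C)C(=O)OC/C=C(/CC)C#CC
F5 | step 11 | 2-[2-ethyl-4-methyl-5-(prop-1-en-2-yl)cyclopent-2-en-1-yl]-3-ethyl-2-methyl-3-vinylhex-4-ynoic acid (diastereomer leading to 25) | CCC1=C[C@@H](C)[C@H](C(C)=C)[C@H]1[C@@](C)(C(=O)O)[C@](CC)(C=C)C#CC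
F6 | step 7 | C4 epimer of 17 | CCC1=C[C@@H](C)[C@H]([C@]2(C)/C=C(/I)CC)[C@H]1CC(=O)O2
F7 | step 7 | C4 epimer of 19 | CCC1=C[C@@H](C)[C@H]([C@]2(C)/C=C(/C#CC)CC)[C@H]1CC(=O)O2
F8 | step 7 | C4 epimer of 21 | CCC1=C[C@@H](C)[C@H]([C@]2(C)/C=C(/C#CC)CC)[C@H]1C(C)C(=O)O2
F9 | step 1 | trimethylsilyl enol ether of (3,4-trans)-4-[(tert-butyldimethylsilyl)oxy]-3-vinylcyclopentanone | C[Si](C)(C)OC1=C[C@@H](C=C)[C@H](O[Si](C)(C)C(C)(C)C)C1
F10 | step 12 | (3R,3aS,7R,7aR)-1,6-diethyl-6-[(E)-2-iodoprop-1-en-1-yl]-3,4,7-trimethyl-3a,6,7,7a-tetrahydro-3H-indene-7-carboxylic acid (C6 as in 28) | CCC1=C[C@@H](C)[C@@H]2C(C)=C[C@@](/C=C(C)/I)(CC)[C@](C)(C(=O)O)[C@@H]12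
A1 | alternative 1 | (2E,4Z,7E,9E,11E,13E)-4,10-diethyl-2,6,8,12-tetramethyl-14-phenyltetradeca-2,4,7,9,11,13-hexaenoic acid (C6 configured as C3 of 28) | OC(=O)/C(C)=C/C(CC)=C\[C@@H](C)/C=C(C)/C=C(CC)/C=C(C)/C=C/c1ccccc1
A2 | alternative 2 | (2E,4E,6E)-3-ethyl-5-methyl-7-phenylhepta-2,4,6-trien-1-yl 2-[2-ethyl-4-methyl-5-(prop-1-en-2-yl)cyclopent-2-en-1-yl]propanoate | CCC1=C[C@@H](C)[C@H](C(C)=C)[C@H]1C(C)C(=O)OC/C=C(CC)/C=C(C)/C=C/c1ccccc1
A3 | alternative 2 | (4E,6E)-2-[2-ethyl-4-methyl-5-(prop-1-en-2-yl)cyclopent-2-en-1-yl]-3-ethyl-2,5-dimethyl-7-phenyl-3-vinylhepta-4,6-dienoic acid | CCC1=C[C@@H](C)[C@H](C(C)=C)[C@H]1[C@@](C)(C(=O)O)[C@](CC)(C=C)/C=C(C)/C=C/c1ccccc1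
A4 | alternative 3 | methyl trans-fused 1,6-diethyl-3,4-dimethyl-3a,7a-dihydro-3H-indene-7-carboxylate | CCC1=C[C@@H](C)[C@@H]2C(C)=CC(CC)=C(C(=O)OC)[C@@H]12
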